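**Plan**

1. Numbering and enabling feature: C1 is the methyl-bearing fusion carbon, C2/C3 are CH2, C4 is the isopropyl carbinol, C5 the fusion CH, C6 the ester carbinol, C7 is CH2, C8 the methyl carbinol, and C9=C10 the alkene (C10 on C1). In the seven-membered ring the C6 oxygen lies 1,4 to the C9=C10 alkene, and the bonds C5–C6 and C1–C10 tie cyclopentane ring A (C1–C5) to the five-carbon chain C6–C10. The ring is therefore a cyclobutanol opened across C6–C10, and that cyclobutane is a [2+2] adduct of ring A with a cyclopentenone.
2. Disconnections, in order: the vanillate C6–O acyl bond; the C4–isopropyl bond (back to a C4 ketone); re-formation of C6–C10 (cyclobutanol with a C9 mesylate); C5–C6 and C1–C10 ([2+2]); the O4–CH2–O6 tether.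
3. Forward order: chiral methylcyclopentenol (ring A) and cyclopentane-1,3-dione are joined through a methylene acetal; irradiation closes the 1,3-dioxane and the cyclobutane; C8 is functionalised on the rigid adduct; fragmentation opens the seven-membered ring; ester and isopropyl group come last.
4. Stereochemistry: C4 (R, from Corey–Bakshi–Shibata reduction) fixes C1 (and transiently C5, C6, C10) through the tether. C8 comes from exo hydroxylation of the photoadduct, C5 from epimerisation next to the C6 ketone, and C6 from a thermodynamically controlled reduction. The final C4 centre is set by addition to the ketone anti to C6 and the C1 methyl.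

Key step: step 4

Conventions and one assumption: locants are those of the target throughout. Exo and endo mean the convex and the concave face of the cyclopentane C6–C10 while it is fused to the cyclobutane. The C9 carbinol configuration drawn for 10–14 is the one expected from hydroxyl-directed hydride delivery; it is erased in step 12.

**Route**

Step 1
Reactants: 1 3-methylcyclopent-2-en-1-one
Product: 2 (R)-3-methylcyclopent-2-en-1-ol
Conditions: (S)-1-methyl-3,3-diphenyltetrahydro-1H,3H-pyrrolo[1,2-c][1,3,2]oxazaborole (10 mol %), catecholborane, toluene, −78 °C; aq. NaOH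
Reagents that add atoms: none
Why: Corey–Bakshi–Shibata reduction, in which the enone binds boron with its larger alkene flank turned away from the catalyst, so hydride should reach the Si face of the carbonyl and give the (R)-allylic alcohol, the only stereocentre carried into the key step; low temperature favours 1,2-reduction over hydroboration.

Step 2
Reactants: 2 (R)-3-methylcyclopent-2-en-1-ol
Product: 3 (3R)-1-methyl-3-[(methylsulfanyl)methoxy]cyclopent-1-ene
Conditions: NaH, THF, 0 °C; ClCH2SMe, NaI (cat.), 0 °C → rt
Reagents that add atoms: chloromethyl methyl sulfide, ClCSC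
Why: Williamson etherification of the alkoxide gives the methylthiomethyl ether under basic conditions, which avoids the acid that would ionise this allylic alcohol; the carbinol centre is not involved.

Step 3
Reactants: 3 (3R)-1-methyl-3-[(methylsulfanyl)methoxy]cyclopent-1-ene; 4 cyclopentane-1,3-dione
Product: 6 3-({[(1R)-3-methylcyclopent-2-en-1-yl]oxy}methoxy)cyclopent-2-en-1-one, via chloromethyl ether 5 (not isolated)
Conditions: SO2Cl2 (1.0 equiv), cyclohexene, CH2Cl2, −78 °C; then 4, i-Pr2NEt, CH2Cl2, −78 °C → rt
Reagents that add atoms: none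
Why: Sulfuryl chloride converts the O,S-acetal into the α-chloro ether without acid (cyclohexene traps the methanesulfenyl chloride that would otherwise add to the ring alkene), and this oxocarbenium-like electrophile alkylates the amine enolate of the dione on oxygen, as in methoxymethylation of cyclic 1,3-diones; the allylic stereocentre is untouched.

Step 4
Reactants: 6 3-({[(1R)-3-methylcyclopent-2-en-1-yl]oxy}methoxy)cyclopent-2-en-1-one
Product: 7 tetracyclic cyclobutane photoadduct (C9 ketone, O4–CH2–O6 dioxane)
Conditions: hν (350 nm lamps, Pyrex), degassed MeCN (0.01 M), rt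
Reagents that add atoms: none
Why: Excitation of the 3-alkoxyenone and intersystem crossing give the triplet, whose β-carbon C6 bonds to C5 in a 6-exo closure that forms the 1,3-dioxane around the O–CH2–O tether and leaves a 1,4-biradical (tertiary at C1, α-acyl at C10) that collapses after spin inversion by C1–C10 bonding to close the cyclobutane. The closest known reaction type is the intramolecular enone–alkene [2+2] photocycloaddition of tethered 3-alkoxycycloalkenones, the first half of a de Mayo sequence. C5 and C1 are controlled by C4, because the dioxane can only be cis-fused to ring A and the enone therefore reaches the alkene face that carries the C4–O bond. C6 and C10 follow from the obligatory cis fusion of the cyclobutane to both five-membered rings, with the tether placing these rings anti across the cyclobutane. The step needs regiocontrol (C10 on the methyl-bearing C1 rather than head-to-tail) and facial control, and both are secured by the four-atom acetal tether anchored at the single stereocentre C4; the endocyclic alkene cannot waste the excitation by cis–trans isomerisation.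

Step 5
Reactants: 7 tetracyclic cyclobutane photoadduct
Product: 8 8-exo-methyl ketone
Conditions: LiN(i-Pr)2, THF, −78 °C; MeI, −78 → −40 °C
Reagents that add atoms: iodomethane, CI
Why: Kinetic enolate alkylation; the enolate forms only towards C8, since removal of the cyclobutane methine H10 would give a strained ring-fusion enolate, and methylation should occur on the convex face, although the C8 configuration is inconsequential because the centre is re-enolised in step 6.

Step 6
Reactants: 8 8-exo-methyl ketone
Product: 9 (8R)-8-hydroxy-8-methyl ketone (hydroxyl exo, methyl endo)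
Conditions: KN(SiMe3)2, THF, −78 °C; 3-phenyl-2-(phenylsulfonyl)oxaziridine, −78 °C; NH4Cl
Reagents that add atoms: 3-phenyl-2-(phenylsulfonyl)oxaziridine, O=S(=O)(c1ccccc1)N1OC1c1ccccc1
Why: Oxaziridine hydroxylation of the tetrasubstituted C8=C9 enolate from the exo face, the concave face being screened by the cyclobutane and the C1 methyl, places the hydroxyl exo and the methyl endo, which is the (8R) carbinol of the target.

Step 7
Reactants: 9 (8R)-8-hydroxy-8-methyl ketone
Product: 10 trans-8,9-diol (9-hydroxyl endo)
Conditions: Me4NBH(OAc)3, MeCN/AcOH (1:1), −20 °C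
Reagents that add atoms: none
Why: Hydroxyl-directed triacetoxyborohydride reduction (Evans–Saksena type), in which the tertiary C8 hydroxyl exchanges onto boron and delivers hydride intramolecularly on the exo face, should give the endo C9 alcohol trans to the C8 hydroxyl; the methylene acetal tolerates acetic acid.

Step 8
Reactants: 10 trans-8,9-diol
Product: 11 9-mesylate with free 8-hydroxyl
Conditions: MsCl, Et3N, CH2Cl2, −20 °C
Reagents that add atoms: methanesulfonyl chloride, CS(=O)(=O)Cl
Why: Sulfene-type mesylation is selective for the secondary C9 hydroxyl over the tertiary one and installs the nucleofuge for the fragmentation; at low temperature the amine does not generate the tertiary alkoxide that would close an epoxide.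

Step 9
Reactants: 11 9-mesylate with free 8-hydroxyl
Product: 12 8-O-TBS ether 9-mesylate
Conditions: t-BuMe2SiOTf, 2,6-lutidine, CH2Cl2, −78 → 0 °C
Reagents that add atoms: tert-butyldimethylsilyl trifluoromethanesulfonate, CC(C)(C)[Si](C)(C)OS(=O)(=O)C(F)(F)F
Why: Silyl triflate silylation of the hindered tertiary alcohol masks the C8 oxygen so that it can neither displace the vicinal mesylate nor take part in a retro-aldol cleavage once the C6 ketone appears; the bulky silyl triflate with lutidine at low temperature leaves the methylene acetal.

Step 10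
Reactants: 12 8-O-TBS ether 9-mesylate
Product: 13 tricyclic 4,6-diol (C6 cyclobutanol)
Conditions: Me3SiOTf, 2,2′-bipyridyl, CH2Cl2, 0 °C → rt; then H2O
Reagents that add atoms: none
Why: Methylene acetal cleavage through the silyl triflate–bipyridyl adduct (a pyridinium intermediate hydrolysed by water) proceeds under nearly neutral conditions, freeing the C4 and C6 hydroxyls without ionising the mesylate or the tertiary silyl ether.

Step 11
Reactants: 13 tricyclic 4,6-diol
Product: 14 4-O-triethylsilyl ether with free cyclobutanol
Conditions: Et3SiCl, imidazole, DMF, 0 °C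
Reagents that add atoms: chlorotriethylsilane, CC[Si](CC)(CC)Cl
Why: Chlorosilane/imidazole silylation distinguishes the secondary C4 hydroxyl from the tertiary cyclobutanol, which stays free to drive the fragmentation.

Step 12
Reactants: 14 4-O-triethylsilyl ether with free cyclobutanol
Product: 15 cis-fused cyclohept-9-en-6-one (H5 cis to the C1 methyl)
Conditions: KOt-Bu (1.1 equiv), THF, −20 → 0 °C
Reagents that add atoms: none
Why: Grob fragmentation of the 1,3-hydroxy mesylate, in which the cyclobutanoxide forms the C6 carbonyl while the C6–C10 bond (brought towards antiperiplanarity with C9–OMs by puckering of the five-membered ring) breaks and mesylate leaves, gives C9=C10 regiospecifically with release of the cyclobutane strain; C1, C4, C5 and C8 are not touched.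

Step 13
Reactants: 15 cis-fused cyclohept-9-en-6-one
Product: 16 trans-fused cyclohept-9-en-6-one (H5 trans to the C1 methyl)
Conditions: K2CO3 (0.2 equiv), MeOH, 0 °C → rt
Reagents that add atoms: none
Why: Base-mediated epimerisation through the C5 enolate should favour the trans fusion, which relieves the cis-1,2 interaction between the C4 silyloxy group and C6; in methanol the enolates are reprotonated much faster than they can expel the β-silyloxy groups.

Step 14
Reactants: 16 trans-fused cyclohept-9-en-6-one
Product: 17 (6S)-alcohol (6-hydroxyl equatorial, on the face of H5)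
Conditions: SmI2 (2.2 equiv), THF, H2O, Et3N, −20 °C, short contact time
Reagents that add atoms: none
Why: Single-electron (ketyl) reduction is expected to give the thermodynamically preferred equatorial alcohol with H6 trans-diaxial to H5, whereas hydride reagents would be expected to attack the face remote from the axial C1 methyl and give the axial epimer; silyl ethers and the isolated alkene should be inert in the short exposure.

Step 15
Reactants: 18 vanillic acid
Product: 20 4-[(tert-butyldimethylsilyl)oxy]-3-methoxybenzoic acid, via bis-silyl vanillate 19 (not isolated)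
Conditions: t-BuMe2SiCl (2.5 equiv), imidazole, DMF, rt; then AcOH, THF/H2O, rt
Reagents that add atoms: tert-butyldimethylsilyl chloride, CC(C)(C)[Si](C)(C)Cl
Why: Silylation of both acidic hydroxyls followed by selective hydrolysis of the labile silyl ester leaves the phenol protected as its silyl ether, which is stable to acylation, mild acid, oxidation and organocerium reagents.

Step 16
Reactants: 17 (6S)-alcohol; 20 4-[(tert-butyldimethylsilyl)oxy]-3-methoxybenzoic acid
Product: 22 6-O-(4-silyloxy-3-methoxybenzoyl) ester, via mixed anhydride 21 (not isolated)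
Conditions: 2,4,6-trichlorobenzoyl chloride, Et3N, THF, rt; then 17, 4-(dimethylamino)pyridine, toluene, rt → 50 °C
Reagents that add atoms: none
Why: Yamaguchi esterification acylates the hindered equatorial C6 hydroxyl through the mixed anhydride and acylpyridinium transfer, with retention at C6 and no effect on the other centres.

Step 17
Reactants: 22 6-O-(4-silyloxy-3-methoxybenzoyl) ester
Product: 23 C4 alcohol
Conditions: pyridinium p-toluenesulfonate (0.2 equiv), MeOH/CH2Cl2, 0 °C → rt
Reagents that add atoms: none
Why: Mild acid methanolysis removes the secondary triethylsilyl ether, while the tertiary and the aryl tert-butyldimethylsilyl ethers, both far more acid-stable, and the ester remain.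

Step 18
Reactants: 23 C4 alcohol
Product: 24 C4 ketone
Conditions: Dess–Martin periodinane, NaHCO3, CH2Cl2, 0 °C → rt
Reagents that add atoms: none
Why: Dess–Martin oxidation under buffered, non-basic conditions gives the β-acyloxy ketone without β-elimination of the vanillate or epimerisation at C5.

Step 19
Reactants: 24 C4 ketone
Product: 25 (4R)-isopropyl carbinol, bis-silyl ether of the target
Conditions: i-PrMgCl, CeCl3 (anhydrous), THF, −78 °C; NH4Cl
Reagents that add atoms: isopropylmagnesium chloride, CC(C)[Mg]Cl
Why: Organocerium addition, whose low basicity suppresses enolisation, β-hydride reduction and attack at the aryl ester, should occur on the ketone face of H5, away from the C5–C6 bond with its acyloxy group and from the axial C1 methyl, giving the tertiary hydroxyl cis to the angular methyl as in the target.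

Step 20
Reactants: 25 (4R)-isopropyl carbinol, bis-silyl ether
Product: 26 CNP0243386.4 (target)
Conditions: Bu4NF, THF, 0 °C → rt; NH4Cl
Reagents that add atoms: none
Why: Fluoride cleaves the aryl and the tertiary allylic silyl ethers under non-acidic conditions, which avoids ionisation of the tertiary allylic alcohol and leaves the hindered ester in place.

**Compound list**

1 | 3-methylcyclopent-2-en-1-one | CC1=CC(=O)CC1 | starting material
2 | (R)-3-methylcyclopent-2-en-1-ol | CC1=C[C@H](O)CC1 | intermediate
3 | (3R)-1-methyl-3-[(methylsulfanyl)methoxy]cyclopent-1-ene | CC1=C[C@H](OCSC)CC1 | intermediate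
4 | cyclopentane-1,3-dione | O=C1CCC(=O)C1 | starting material
5 | (3R)-3-(chloromethoxy)-1-methylcyclopent-1-ene | CC1=C[C@H](OCCl)CC1 | intermediate (not isolated)
6 | 3-({[(1R)-3-methylcyclopent-2-en-1-yl]oxy}methoxy)cyclopent-2-en-1-one | CC1=C[C@H](OCOC2=CC(=O)CC2)CC1 | intermediate
7 | photoadduct: cyclobutane C1–C5–C6–C10 cis-fused to ring A (C1–C5) and, on the opposite face, to the C9-oxo cyclopentane C6–C10; O4–CH2–O6 1,3-dioxane cis to ring A; 1-methyl; 4R | C[C@@]12CC[C@H]3OCO[C@]4(CCC(=O)[C@@H]41)[C@@H]23 | intermediate
8 | 7 with an exo methyl group at C8 | C[C@@]12CC[C@H]3OCO[C@]4(C[C@@H](C)C(=O)[C@@H]41)[C@@H]23 | intermediate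
9 | (8R)-8-hydroxy-8-methyl derivative of 7 (hydroxyl exo, methyl endo) | C[C@@]12CC[C@H]3OCO[C@]4(C[C@@](C)(O)C(=O)[C@@H]41)[C@@H]23 | intermediate
10 | 9-endo alcohol of 9 (trans-8,9-diol) | C[C@@]12CC[C@H]3OCO[C@]4(C[C@@](C)(O)[C@H](O)[C@@H]41)[C@@H]23 | intermediate
11 | 9-O-methanesulfonate of 10 (8-hydroxyl free) | C[C@@]12CC[C@H]3OCO[C@]4(C[C@@](C)(O)[C@H](OS(C)(=O)=O)[C@@H]41)[C@@H]23 | intermediate
12 | 8-O-tert-butyldimethylsilyl ether of 11 | C[C@@]12CC[C@H]3OCO[C@]4(C[C@@](C)(O[Si](C)(C)C(C)(C)C)[C@H](OS(C)(=O)=O)[C@@H]41)[C@@H]23 | intermediate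
13 | tricyclic 4,6-diol from 12 (acetal carbon removed; tertiary cyclobutanol at C6, secondary alcohol at C4) | C[C@]12CC[C@@H](O)[C@H]1[C@]3(O)C[C@@](C)(O[Si](C)(C)C(C)(C)C)[C@H](OS(C)(=O)=O)[C@@H]32 | intermediate
14 | 4-O-triethylsilyl ether of 13 | C[C@]12CC[C@@H](O[Si](CC)(CC)CC)[C@H]1[C@]3(O)C[C@@](C)(O[Si](C)(C)C(C)(C)C)[C@H](OS(C)(=O)=O)[C@@H]32 | intermediate
15 | cis-fused hydroazulenone: C6 ketone, C9=C10, 4-OSiEt3, 8-OSi(t-Bu)Me2, 1,8-dimethyl; H5 cis to the C1 methyl | C[C@]12CC[C@@H](O[Si](CC)(CC)CC)[C@H]1C(=O)C[C@@](C)(O[Si](C)(C)C(C)(C)C)C=C2 | intermediate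
16 | trans-fused C5 epimer of 15 (H5 trans to the C1 methyl) | C[C@]12CC[C@@H](O[Si](CC)(CC)CC)[C@@H]1C(=O)C[C@@](C)(O[Si](C)(C)C(C)(C)C)C=C2 | intermediate
17 | (6S)-alcohol of 16 (6-hydroxyl on the face of H5) | C[C@]12CC[C@@H](O[Si](CC)(CC)CC)[C@@H]1[C@@H](O)C[C@@](C)(O[Si](C)(C)C(C)(C)C)C=C2 | intermediate
18 | vanillic acid | COc1cc(C(=O)O)ccc1O | starting material
19 | tert-butyldimethylsilyl 4-[(tert-butyldimethylsilyl)oxy]-3-methoxybenzoate | COc1cc(C(=O)O[Si](C)(C)C(C)(C)C)ccc1O[Si](C)(C)C(C)(C)C | intermediate (not isolated)
20 | 4-[(tert-butyldimethylsilyl)oxy]-3-methoxybenzoic acid | COc1cc(C(=O)O)ccc1O[Si](C)(C)C(C)(C)C | intermediate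
21 | 4-[(tert-butyldimethylsilyl)oxy]-3-methoxybenzoic 2,4,6-trichlorobenzoic anhydride | COc1cc(C(=O)OC(=O)c2c(Cl)cc(Cl)cc2Cl)ccc1O[Si](C)(C)C(C)(C)C | intermediate (not isolated)
22 | 6-O-[4-(tert-butyldimethylsilyloxy)-3-methoxybenzoyl] ester of 17 | C[C@]12CC[C@@H](O[Si](CC)(CC)CC)[C@@H]1[C@@H](OC(=O)c1ccc(O[Si](C)(C)C(C)(C)C)c(OC)c1)C[C@@](C)(O[Si](C)(C)C(C)(C)C)C=C2 | intermediate
23 | C4 alcohol from 22 (triethylsilyl group removed) | C[C@]12CC[C@@H](O)[C@@H]1[C@@H](OC(=O)c1ccc(O[Si](C)(C)C(C)(C)C)c(OC)c1)C[C@@](C)(O[Si](C)(C)C(C)(C)C)C=C2 | intermediate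
24 | C4 ketone from 23 | C[C@]12CCC(=O)[C@@H]1[C@@H](OC(=O)c1ccc(O[Si](C)(C)C(C)(C)C)c(OC)c1)C[C@@](C)(O[Si](C)(C)C(C)(C)C)C=C2 | intermediate
25 | (4R)-4-hydroxy-4-isopropyl compound, 8-O- and phenol-O-silyl ether of the target | C[C@]12CC[C@@](O)(C(C)C)[C@@H]1[C@@H](OC(=O)c1ccc(O[Si](C)(C)C(C)(C)C)c(OC)c1)C[C@@](C)(O[Si](C)(C)C(C)(C)C)C=C2 | intermediate
26 | CNP0243386.4: (1R,4R,5S,6S,8R)-4,8-dihydroxy-4-isopropyl-1,8-dimethyl-trans-hydroazul-9-en-6-yl 4-hydroxy-3-methoxybenzoate (locants as defined in the plan) | COc1cc(C(=O)O[C@H]2C[C@@](C)(O)C=C[C@@]3(C)CC[C@@](O)(C(C)C)[C@H]23)ccc1O | target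

**Totals**

Total step count: 20. Longest linear sequence: 19 steps (steps 1–14 and 16–20; step 15 is a one-step side branch).

**Steps most likely to fail**

Step 12 (fragmentation). What may go wrong: the breaking C6–C10 bond may not come close enough to antiperiplanar with the endo C9–O bond in the flattened, heavily substituted five-membered ring, so that the alkoxide fragments slowly and elimination or substitution at C9 competes. The fallback replaces the endo sulfonate by an exo epoxide nucleofuge and a titanium template; it sets out from 11 and returns at 15. The methylene acetal of 11 is cleaved as in step 10 (Me3SiOTf, 2,2′-bipyridyl; H2O) to the triol mesylate F1, and the secondary C4 hydroxyl is silylated (Et3SiCl, imidazole) to the triethylsilyl ether F2. K2CO3 in MeOH lets the tertiary C8 alkoxide displace the endo mesylate with inversion to give the exo 8,9-epoxy cyclobutanol F3. Ti(OiPr)4 in CH2Cl2 at 40 °C binds the cyclobutanol and the syn epoxide oxygen and should trigger the epoxy-alcohol fragmentation (C6–C10 cleavage with opening of the C9–O bond) to the hydroxy ketone F4. Silylation of its tertiary hydroxyl (t-BuMe2SiOTf, 2,6-lutidine, −78 °C) gives 15.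

Step 14 (C6 reduction). What may go wrong: loss of thermodynamic control, giving a mixture of C6 epimers, or reductive cleavage of the allylic C8–O bond by the strongly reducing samarium/amine/water system. The fallback uses kinetic reduction followed by inversion; it sets out from 16 and returns at 17. LiB(s-Bu)3H (THF, −78 °C) should attack the ketone from the face remote from the axial C1 methyl and give the axial 6-epi alcohol F5. Mitsunobu inversion (PPh3, diisopropyl azodicarboxylate, 4-nitrobenzoic acid, toluene) converts it into the equatorial 4-nitrobenzoate F6, and methanolysis (K2CO3, MeOH) gives 17.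

Step 19 (isopropyl addition). What may go wrong: deprotonation at C5 by the organometallic followed by β-elimination of the C6 vanillate, or β-hydride transfer from the isopropyl reagent to the hindered ketone. The fallback uses an sp2 nucleophile without β-hydrogens and then saturates it; it sets out from 24 and returns at 25. Isopropenylmagnesium bromide with CeCl3 (THF, −78 °C) adds to the same ketone face to give the isopropenyl carbinol F7. Hydroxyl-directed hydrogenation with [Ir(cod)(PCy3)(py)]PF6 under H2 (CH2Cl2, rt) reduces the 1,1-disubstituted alkene next to the free C4 hydroxyl and should leave the hindered C9=C10 alkene, giving 25.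

**Further compounds**

F1 | step 12 | tricyclic 4,6,8-triol 9-mesylate (acetal of 11 removed) | C[C@]12CC[C@@H](O)[C@H]1[C@]3(O)C[C@@](C)(O)[C@H](OS(C)(=O)=O)[C@@H]32
F2 | step 12 | 4-O-triethylsilyl ether of F1 | C[C@]12CC[C@@H](O[Si](CC)(CC)CC)[C@H]1[C@]3(O)C[C@@](C)(O)[C@H](OS(C)(=O)=O)[C@@H]32
F3 | step 12 | exo 8,9-epoxy cyclobutanol (4-O-triethylsilyl) | C[C@]12CC[C@@H](O[Si](CC)(CC)CC)[C@H]1[C@]3(O)C[C@@]4(C)O[C@H]4[C@@H]32
F4 | step 12 | cis-fused hydroazulenone with free 8-hydroxyl (8-O-desilyl 15) | C[C@]12CC[C@@H](O[Si](CC)(CC)CC)[C@H]1C(=O)C[C@@](C)(O)C=C2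
F5 | step 14 | (6R)-alcohol, C6 epimer of 17 (axial hydroxyl) | C[C@]12CC[C@@H](O[Si](CC)(CC)CC)[C@@H]1[C@H](O)C[C@@](C)(O[Si](C)(C)C(C)(C)C)C=C2
F6 | step 14 | 6-O-(4-nitrobenzoyl) ester of 17 | C[C@]12CC[C@@H](O[Si](CC)(CC)CC)[C@@H]1[C@@H](OC(=O)c1ccc(cc1)[N+](=O)[O-])C[C@@](C)(O[Si](C)(C)C(C)(C)C)C=C2
F7 | step 19 | 4-isopropenyl analogue of 25 | C[C@]12CC[C@@](O)(C(C)=C)[C@@H]1[C@@H](OC(=O)c1ccc(O[Si](C)(C)C(C)(C)C)c(OC)c1)C[C@@](C)(O[Si](C)(C)C(C)(C)C)C=C2
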